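**Retrosynthetic overview**
1. Deoxycaespitol ⇐ oxanyl‑cyclohexene: the ring Br/Cl pair goes in last (chlorohydrin, then tertiary bromide, then thermal 1,2‑halogen interchange).
2. Oxanyl‑cyclohexene ⇐ acyclic dienol: the oxane is closed by Co–H Markovnikov hydroalkoxylation, which sets C6 (second ring formed).
3. Dienol ⇐ C9 alkenyl iodide + C6 alkyl iodide: a Pd‑catalysed alkenyl–alkyl Negishi coupling makes the C5–C6 bond that joins the halves.
4. Alkenyl iodide ⇐ isoprene + acrolein by asymmetric Diels–Alder reaction (cyclohexene ring formed first, sets C1′), then methyl ketone and Shapiro iodination.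
5. Alkyl iodide ⇐ 2‑cyclopropylpropan‑2‑ol via the homoallyl chloride, Shi epoxidation and bromide opening (sets C3).

Labels: oxane O1, C2 (CMe2), C3 (CHBr), C4, C5, C6 (C–Me bearing the carbocycle); cyclohexane C1′ (attached to C6), C3′ (CHBr), C4′ (CClMe).
Assumption: the catalyst enantiomers named are those expected to give the drawn configurations; the antipodes are equally available if the sense is opposite.

**Branch A**

Step 1
Reactants: 1 isoprene; 2 acrolein
Product: 3 (1R)-4-methylcyclohex-3-ene-1-carbaldehyde
Conditions: (5S)-5-benzyl-2,2,3-trimethylimidazolidin-4-one·HCl (10 mol%), MeNO2/H2O 95:5, rt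
Reagents that add atoms: none
Why: Iminium‑catalysed Diels–Alder reaction with "para" regiochemistry; the benzyl group of the catalyst shields one face of the (E)-iminium, so C1′ is formed R (ee about 90%, upgraded at 6).

Step 2
Reactants: 3 (1R)-4-methylcyclohex-3-ene-1-carbaldehyde
Product: 4 1-[(1R)-4-methylcyclohex-3-en-1-yl]ethan-1-ol (about 1:1 at the carbinol carbon)
Conditions: MeMgBr, THF, −78 °C
Reagents that add atoms: methylmagnesium bromide, C[Mg]Br
Why: Grignard 1,2‑addition at low temperature without α‑epimerisation; the new carbinol centre is destroyed in step 3.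

Step 3
Reactants: 4 1-[(1R)-4-methylcyclohex-3-en-1-yl]ethan-1-ol
Product: 5 1-[(1R)-4-methylcyclohex-3-en-1-yl]ethan-1-one
Conditions: Dess–Martin periodinane, NaHCO3, CH2Cl2, 0 °C → rt
Reagents that add atoms: none
Why: Buffered Dess–Martin oxidation is neutral and does not epimerise the α‑stereocentre C1′.

Step 4
Reactants: 5 1-[(1R)-4-methylcyclohex-3-en-1-yl]ethan-1-one
Product: 6 (E)-N′-{1-[(1R)-4-methylcyclohex-3-en-1-yl]ethylidene}-2,4,6-triisopropylbenzenesulfonohydrazide
Conditions: 2,4,6-triisopropylbenzenesulfonyl hydrazide, PPTS (cat.), THF, rt; recrystallise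
Reagents that add atoms: trisyl hydrazide, CC(C)c1cc(C(C)C)c(S(=O)(=O)NN)c(C(C)C)c1
Why: Hydrazone condensation; the E isomer (N–N syn to CH3) is set up for Shapiro deprotonation at the methyl group, and the crystalline solid allows the ee to be raised.

Step 5
Reactants: 6 trisylhydrazone of ketone 5
Product: 7 (4R)-4-(1-iodoethenyl)-1-methylcyclohex-1-ene
Conditions: n‑BuLi (2.2 equiv), THF, −78 → 0 °C; then I2, THF, −78 °C
Reagents that add atoms: iodine, II
Why: Shapiro reaction: the dianion is formed at the syn methyl group and loses sulfinate and N2 to give the 1‑substituted vinyllithium, which iodine traps. C1′–H is not touched, and isolating the iodide keeps sulfinate and excess base out of the Pd coupling.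

**Branch B**

Step 6
Reactants: 8 2-cyclopropylpropan-2-ol
Product: 9 5-chloro-2-methylpent-2-ene
Conditions: conc. HCl (37%), 0 °C → rt; pentane extraction, distillation
Reagents that add atoms: hydrogen chloride, Cl
Why: Julia cyclopropylcarbinyl→homoallyl rearrangement: chloride opens the ring of the tertiary cyclopropylcarbinyl cation at CH2 and gives the trisubstituted alkene; no stereocentre is formed.

Step 7
Reactants: 9 5-chloro-2-methylpent-2-ene
Product: 10 (3R)-3-(2-chloroethyl)-2,2-dimethyloxirane
Conditions: D‑fructose‑derived Shi ketone (30 mol%), Oxone, K2CO3, Bu4NHSO4, MeCN/DMM–aqueous buffer (pH 10.5), 0 °C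
Reagents that add atoms: Oxone (KHSO5), OOS(=O)(=O)[O-].[K+]
Why: Shi asymmetric epoxidation (chiral dioxirane, spiro transition state) of a trisubstituted alkene; it sets the future C3 as the R epoxide.

Step 8
Reactants: 10 (3R)-3-(2-chloroethyl)-2,2-dimethyloxirane
Product: 11 (3S)-3-bromo-5-chloro-2-methylpentan-2-ol
Conditions: Li2NiBr4, THF, 0 °C → rt; pH 7 buffer work‑up
Reagents that add atoms: dilithium tetrabromonickelate, [Li+].[Li+].Br[Ni-2](Br)(Br)Br
Why: Soft bromide opens the epoxide by SN2 at the less substituted carbon with inversion, giving the (S)-secondary bromide next to the tertiary alcohol; the primary chloride is inert.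

Step 9
Reactants: 11 (3S)-3-bromo-5-chloro-2-methylpentan-2-ol
Product: 12 {[(3S)-3-bromo-5-chloro-2-methylpentan-2-yl]oxy}triethylsilane
Conditions: TESOTf, 2,6‑lutidine, CH2Cl2, −78 → 0 °C
Reagents that add atoms: triethylsilyl triflate, CC[Si](CC)(CC)OS(=O)(=O)C(F)(F)F
Why: Silylation of the tertiary alcohol stops the bromohydrin from closing back to the epoxide and from quenching the organozinc in step 11.

Step 10
Reactants: 12 {[(3S)-3-bromo-5-chloro-2-methylpentan-2-yl]oxy}triethylsilane
Product: 13 {[(3S)-3-bromo-5-iodo-2-methylpentan-2-yl]oxy}triethylsilane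
Conditions: NaI (5 equiv), NaHCO3 (cat.), butan-2-one, 75 °C, dark
Reagents that add atoms: sodium iodide, [Na+].[I-]
Why: Finkelstein exchange occurs only at the unhindered primary chloride; the secondary bromide flanked by a quaternary carbon is inert to SN2, so C3 is not scrambled.

**Union and endgame**

Step 11
Reactants: 7 (4R)-4-(1-iodoethenyl)-1-methylcyclohex-1-ene; 13 {[(3S)-3-bromo-5-iodo-2-methylpentan-2-yl]oxy}triethylsilane
Product: 14 (3S)-3-bromo-2-methyl-6-[(1R)-4-methylcyclohex-3-en-1-yl]hept-6-en-2-ol
Conditions: 7, t‑BuLi (2.0 equiv), THF/Et2O, −78 °C; ZnCl2, −78 °C → rt; then 13, Pd2(dba)3 (2 mol%), PCyp3 (8 mol%), N‑methylimidazole, THF/NMP, 80 °C; work‑up with 1 M HCl, THF/MeOH, 0 °C → rt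
Reagents that add atoms: none (both carbon fragments are the numbered reactants)
Why: Li–I exchange and transmetalation give the alkenylzinc chloride, and a Pd/trialkylphosphine Negishi alkyl–alkenyl coupling forms C5–C6. Oxidative addition is SN2‑like and occurs only at the primary C–I, not at the hindered secondary C–Br; the acidic work‑up removes the TES group, and C1′ and C3 are untouched.

Step 12
Reactants: 14 (3S)-3-bromo-2-methyl-6-[(1R)-4-methylcyclohex-3-en-1-yl]hept-6-en-2-ol
Product: 15 (3S,6R)-3-bromo-2,2,6-trimethyl-6-[(1R)-4-methylcyclohex-3-en-1-yl]oxane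
Conditions: chiral (salen)Co(II) (5 mol%, enantiomer chosen by screening), N‑fluoro‑2,4,6‑trimethylpyridinium triflate, (Me2SiH)2O, PhCF3, 0 °C
Reagents that add atoms: none
Why: Proposed new method: a chiral (salen)Co–H catalyst is asked to control the configuration of a fully substituted ether carbon in a six‑membered ring closure. Co(III)–H transfers H• to the terminal CH2 of the 1,1‑disubstituted alkene (faster than to the trisubstituted ring alkene); the tertiary C6 radical is captured as alkyl–Co(III) and oxidised to alkyl–Co(IV), which the tertiary OH displaces through a chair transition state (cyclohexenyl equatorial, new CH3 axial, Br equatorial). Because the radical and alkyl–Co diastereomers interconvert, the salen ligand selects the face (Curtin–Hammett) and reinforces the chair preference set by the equatorial C3–Br, giving 6R. The closest known reaction type is Co(salen)/N‑fluoropyridinium/silane hydrogen‑atom‑transfer, radical‑polar‑crossover hydroalkoxylation of unactivated alkenes (racemic oxane closures; enantioselective only for simpler oxolanes).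

Step 13
Reactants: 15 (3S,6R)-3-bromo-2,2,6-trimethyl-6-[(1R)-4-methylcyclohex-3-en-1-yl]oxane
Product: 16 (1S,2S,4R)-4-[(2R,5S)-5-bromo-2,6,6-trimethyloxan-2-yl]-2-chloro-1-methylcyclohexan-1-ol
Conditions: trichloroisocyanuric acid (0.4 equiv), acetone/H2O 4:1, 0 °C
Reagents that add atoms: trichloroisocyanuric acid, ClN1C(=O)N(Cl)C(=O)N(Cl)C1=O; water, O
Why: Chlorohydrin formation is Markovnikov and trans‑diaxial (Fürst–Plattner): only the chloronium anti to the equatorial C1′ substituent can be opened by water at the tertiary carbon through a chair‑like transition state (the same sense as limonene with NBS/H2O). This gives axial Cl at C3′ (trans to the oxanyl group) and axial OH at C4′ (cis to it).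

Step 14
Reactants: 16 (1S,2S,4R)-4-[(2R,5S)-5-bromo-2,6,6-trimethyloxan-2-yl]-2-chloro-1-methylcyclohexan-1-ol
Product: 17 (3S,6R)-3-bromo-6-[(1R,3S,4S)-4-bromo-3-chloro-4-methylcyclohexyl]-2,2,6-trimethyloxane
Conditions: TMSBr (1.5 equiv), CH2Cl2, −40 → 0 °C; solid NaHCO3 quench
Reagents that add atoms: bromotrimethylsilane, C[Si](C)(C)Br
Why: SN1 substitution of the tertiary carbinol with neighbouring‑group participation: the antiperiplanar axial chlorine bridges the developing cation and bromide opens the chloronium at the tertiary carbon anti to Cl. The net result is retention at C4′ and the trans‑diaxial tertiary‑Br/secondary‑Cl compound.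

Step 15
Reactants: 17 (3S,6R)-3-bromo-6-[(1R,3S,4S)-4-bromo-3-chloro-4-methylcyclohexyl]-2,2,6-trimethyloxane
Product: 18 deoxycaespitol, (3S,6R)-3-bromo-6-[(1R,3R,4R)-3-bromo-4-chloro-4-methylcyclohexyl]-2,2,6-trimethyloxane
Conditions: solid K2CO3 (acid scavenger), toluene, 90 °C, sealed tube, to equilibrium; chromatography, recovered 17 recycled
Reagents that add atoms: none
Why: Thermal diaxial→diequatorial 1,2‑halogen interchange (dyotropic rearrangement, as for 5α,6β‑dihalocholestanes): the antiperiplanar Br and Cl migrate across C3′–C4′, each staying on its own face, with inversion at both carbons. Br ends at C3′ cis to the oxanyl group and Cl at C4′ trans to it, which is the 3′R,4′R diequatorial pair; the equilibrium position is not established for this system.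

**Compound list**
1 | isoprene | C=CC(C)=C | starting material
2 | acrolein | C=CC=O | starting material
3 | (1R)-4-methylcyclohex-3-ene-1-carbaldehyde | O=C[C@@H]1CCC(C)=CC1 | intermediate
4 | 1-[(1R)-4-methylcyclohex-3-en-1-yl]ethan-1-ol | CC(O)[C@@H]1CCC(C)=CC1 | intermediate
5 | 1-[(1R)-4-methylcyclohex-3-en-1-yl]ethan-1-one | CC(=O)[C@@H]1CCC(C)=CC1 | intermediate
6 | (E)-N′-{1-[(1R)-4-methylcyclohex-3-en-1-yl]ethylidene}-2,4,6-triisopropylbenzenesulfonohydrazide | C/C(=N\NS(=O)(=O)c1c(C(C)C)cc(C(C)C)cc1C(C)C)[C@@H]1CCC(C)=CC1 | intermediate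
7 | (4R)-4-(1-iodoethenyl)-1-methylcyclohex-1-ene | C=C(I)[C@@H]1CCC(C)=CC1 | intermediate
8 | 2-cyclopropylpropan-2-ol | CC(C)(O)C1CC1 | starting material
9 | 5-chloro-2-methylpent-2-ene | CC(C)=CCCCl | intermediate
10 | (3R)-3-(2-chloroethyl)-2,2-dimethyloxirane | CC1(C)O[C@@H]1CCCl | intermediate
11 | (3S)-3-bromo-5-chloro-2-methylpentan-2-ol | CC(C)(O)[C@@H](Br)CCCl | intermediate
12 | {[(3S)-3-bromo-5-chloro-2-methylpentan-2-yl]oxy}triethylsilane | CC[Si](CC)(CC)OC(C)(C)[C@@H](Br)CCCl | intermediate
13 | {[(3S)-3-bromo-5-iodo-2-methylpentan-2-yl]oxy}triethylsilane | CC[Si](CC)(CC)OC(C)(C)[C@@H](Br)CCI | intermediate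
14 | (3S)-3-bromo-2-methyl-6-[(1R)-4-methylcyclohex-3-en-1-yl]hept-6-en-2-ol | CC(C)(O)[C@@H](Br)CCC(=C)[C@@H]1CCC(C)=CC1 | intermediate
15 | (3S,6R)-3-bromo-2,2,6-trimethyl-6-[(1R)-4-methylcyclohex-3-en-1-yl]oxane | CC1(C)O[C@@](C)([C@@H]2CCC(C)=CC2)CC[C@@H]1Br | intermediate
16 | (1S,2S,4R)-4-[(2R,5S)-5-bromo-2,6,6-trimethyloxan-2-yl]-2-chloro-1-methylcyclohexan-1-ol | CC1(C)O[C@@](C)([C@@H]2CC[C@](C)(O)[C@@H](Cl)C2)CC[C@@H]1Br | intermediate
17 | (3S,6R)-3-bromo-6-[(1R,3S,4S)-4-bromo-3-chloro-4-methylcyclohexyl]-2,2,6-trimethyloxane | CC1(C)O[C@@](C)([C@@H]2CC[C@](C)(Br)[C@@H](Cl)C2)CC[C@@H]1Br | intermediate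
18 | deoxycaespitol, (3S,6R)-3-bromo-6-[(1R,3R,4R)-3-bromo-4-chloro-4-methylcyclohexyl]-2,2,6-trimethyloxane | CC1(C)O[C@@](C)([C@@H]2CC[C@@](C)(Cl)[C@H](Br)C2)CC[C@@H]1Br | target

**Step count**
Total steps: 15. Longest linear sequence: 10 (steps 1–5 or 6–10, then 11–15).

**Steps most likely to fail**
1. Step 12 (proposed new step). The risks are insufficient catalyst control at C6 and hydrogen‑atom transfer to the ring alkene. Fallback (known chemistry): set the C6 carbinol before ring closure.
   - Convert ketone 5 to the (E)-allylic alcohol (HWE, DIBAL), apply Sharpless asymmetric epoxidation and open with Red‑Al to the 1,3‑diol.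
   - Tosylate the primary alcohol and couple with 2‑methylprop‑1‑enylmagnesium bromide under Cu catalysis to give (R,R)-α‑bisabolol.
   - Close the oxane by bromonium‑induced 6‑endo etherification (BDSB or TBCO), in which the chair transition state places Br and the carbocycle equatorial, to reach 15.
2. Step 15 (with step 14). The risks are an unfavourable interchange equilibrium (the product carries an axial C4′ methyl), elimination, and acid cleavage of the di‑tertiary ether during bromide formation. Fallback: reach the target under kinetic control through the syn‑face bromonium ion.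
   - Shi epoxidation of 15 on the face anti to the oxanyl group.
   - MgBr2·OEt2 opening at the tertiary carbon (axial Br at C4′, axial OH at C3′).
   - Ph3P/NCS: the anti bromine displaces the oxyphosphonium with anchimeric assistance and chloride opens the bromonium at the tertiary carbon to give 18.
3. Step 11. The risks are β‑hydride elimination of the alkylpalladium intermediate and incomplete formation of the alkenylzinc. Fallback: reverse the polarity and carry C3 as the epoxide. Use alkenyl iodide 7 as the electrophile in a B‑alkyl Suzuki–Miyaura coupling with the 9‑BBN adduct of (R)-2,2-dimethyl-3-vinyloxirane, then open the epoxide with Li2NiBr4 after the coupling to give 14.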